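**Plan**
- Retrosynthetic cuts: C1a–C1' and C1'–C2' (one-flask union of a ring A C1-carbaldehyde, a 3,5-dialkoxyphenol and i-BuMgBr), the two aryl–CHO bonds at C3a and C5a, then C1–C2 and C5–C10 of the decalin (intramolecular Diels–Alder), and the olefin bonds C1=C10, C4=C5 and C2=C3 of an acyclic triene derived from (R)-α-terpineol.
- Enabling feature: C1' is a methine bonded to arene carbon C1a, isobutyl carbon C2' and ring A carbon C1, and the neighbouring arene carbon C2a carries oxygen. C1' can therefore be the carbonyl carbon of a C1 aldehyde and then the exocyclic carbon of an ortho-quinone methide of the phloroglucinol ring.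
- Forward order: the terpineol ring is opened, three olefinations build the triene, rings A and B close together in one cycloaddition, C4 is oxygenated, arene and isobutyl group are joined at C1', and the arene is formylated twice and unmasked.
- Stereochemistry: C7 comes from (R)-α-terpineol; C5 and C10 from the endo, chair-like cycloaddition with the C7 group equatorial; C1 from the E enoate; C4 from α-face epoxidation anti to the C10 methyl; C1' from A1,3-controlled addition to the quinone methide anti to C10.

Key step: step 12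

Numbering and assumption: eudesmane numbering is used for the decalin (ring A = C1–C5, C10; ring B = C5–C10; C11 = side-chain carbinol carbon), C1'/C2' for the benzylic methine and the isobutyl CH2, and C1a–C6a for the arene. Every decalin below is trans-fused with 5α-H, 10β-CH3 and the C7 side chain β (equatorial). (R)-α-terpineol of high enantiomeric purity is assumed, because its single stereocenter relays all the others.

**Step 1**
Reactants: 1 (R)-α-terpineol
Product: 2 (R)-α-terpineol triethylsilyl ether
Conditions: TESOTf, 2,6-lutidine, CH2Cl2, 0 °C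
Reagents that add atoms: triethylsilyl trifluoromethanesulfonate (TESOTf), CC[Si](CC)(CC)OS(=O)(=O)C(F)(F)F
Why: Silylation of a tertiary alcohol with a silyl triflate and a hindered pyridine base is routine, and the ether keeps the carbinol from closing a lactol onto the aldehyde made next and lasts until the final acid treatment.

**Step 2**
Reactants: 2 (R)-α-terpineol triethylsilyl ether
Product: 4 (R)-6-oxo-3-[2-(triethylsilyloxy)propan-2-yl]heptanal, via secondary ozonide 3 (not isolated)
Conditions: O3, CH2Cl2, −78 °C; then PPh3, −78 °C → rt; used crude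
Reagents that add atoms: ozone, [O-][O+]=O
Why: Ozonolysis (Criegee mechanism) of the only alkene with reductive work-up should give the methyl ketone (future C10 with its methyl) and the aldehyde (future C5) without touching the stereocenter, and immediate use avoids intramolecular aldol condensation.

**Step 3**
Reactants: 4 (R)-6-oxo-3-[2-(triethylsilyloxy)propan-2-yl]heptanal; 5 2-(triphenylphosphoranylidene)propanal
Product: 6 (2E,5R)-2-methyl-8-oxo-5-[2-(triethylsilyloxy)propan-2-yl]non-2-enal
Conditions: toluene, 80 °C
Reagents that add atoms: 2-(triphenylphosphoranylidene)propanal 5, CC(C=O)=P(c1ccccc1)(c1ccccc1)c1ccccc1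
Why: Wittig olefination with a formyl-stabilised ylide takes the aldehyde and leaves the ketone alone, and stabilised ylides give the E trisubstituted enal (C4=C5).

**Step 4**
Reactants: 6 (2E,5R)-2-methyl-8-oxo-5-[2-(triethylsilyloxy)propan-2-yl]non-2-enal
Product: 7 (5R,7E)-8-methyl-5-[2-(triethylsilyloxy)propan-2-yl]deca-7,9-dien-2-one
Conditions: Ph3PCH3Br, n-BuLi, THF, 0 °C; then 6 (1.0 equiv ylide), −78 → −30 °C
Reagents that add atoms: methyltriphenylphosphonium bromide, C[P+](c1ccccc1)(c1ccccc1)c1ccccc1.[Br-]
Why: Wittig methylenation with one equivalent of the non-stabilised ylide at low temperature takes the aldehyde much faster than the methyl ketone and completes the E 2-methyl-1,3-diene (C2=C3–C4=C5).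

**Step 5**
Reactants: 7 (5R,7E)-8-methyl-5-[2-(triethylsilyloxy)propan-2-yl]deca-7,9-dien-2-one; 8 triethyl phosphonoacetate
Product: 9 ethyl (2E,6R,8E)-3,9-dimethyl-6-[2-(triethylsilyloxy)propan-2-yl]undeca-2,8,10-trienoate
Conditions: 8, NaH, THF, 0 °C; then 7, 0 → 50 °C; chromatography removes the 2Z isomer
Reagents that add atoms: triethyl phosphonoacetate 8, CCOC(=O)CP(=O)(OCC)OCC
Why: Horner–Wadsworth–Emmons olefination of the methyl ketone should give the enoate with the ester trans to the longer chain as the main isomer, and the minor isomer is removed because this geometry is carried over to C1.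

**Step 6**
Reactants: 9 ethyl (2E,6R,8E)-3,9-dimethyl-6-[2-(triethylsilyloxy)propan-2-yl]undeca-2,8,10-trienoate
Product: 10 ethyl 11-(triethylsilyloxy)eudesm-3-ene-1β-carboxylate
Conditions: toluene (0.01 M), BHT (cat.), 190 °C, sealed tube
Reagents that add atoms: none
Why: Thermal type 1 intramolecular Diels–Alder reaction in which the tether closes ring B as a chair (bond C5–C10) and ring A forms as the cyclohexene (bond C1–C2): the bulky C7 group sits equatorial and the ester and C10 methyl sit endo, which should give the trans fusion (5α-H, 10β-CH3) relative to C7, while suprafacial addition to the E enoate places the ester at C1 cis to the C10 methyl (1β); any cis-fused isomer is removed by chromatography.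

**Step 7**
Reactants: 10 ethyl 11-(triethylsilyloxy)eudesm-3-ene-1β-carboxylate
Product: 11 ethyl 3α,4α-epoxy-11-(triethylsilyloxy)eudesmane-1β-carboxylate
Conditions: mCPBA, NaHCO3, CH2Cl2, 0 °C
Reagents that add atoms: 3-chloroperoxybenzoic acid (mCPBA), OOC(=O)c1cccc(Cl)c1
Why: Prilezhaev epoxidation of the trisubstituted C3=C4 alkene should occur on the α face because the axial C10 methyl shields the β face, which fixes the C4–O bond as α.

**Step 8**
Reactants: 11 ethyl 3α,4α-epoxy-11-(triethylsilyloxy)eudesmane-1β-carboxylate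
Product: 12 1β-(hydroxymethyl)-11-(triethylsilyloxy)eudesman-4α-ol
Conditions: LiAlH4, THF, 0 °C → reflux; aqueous NaOH work-up
Reagents that add atoms: none
Why: Hydride reduction in which LiAlH4 converts the ester into the primary alcohol and opens the epoxide by SN2 attack at the secondary carbon C3 (the β approach to C4 is blocked by the C10 methyl), so the C4–O bond of step 7 is kept and C4 becomes the 4α-carbinol with a 4β-methyl.

**Step 9**
Reactants: 12 1β-(hydroxymethyl)-11-(triethylsilyloxy)eudesman-4α-ol
Product: 13 1β-[(triethylsilyloxy)methyl]-4α,11-bis(triethylsilyloxy)eudesmane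
Conditions: TESOTf (2.5 equiv), 2,6-lutidine, CH2Cl2, −78 → 0 °C
Reagents that add atoms: triethylsilyl trifluoromethanesulfonate (TESOTf), CC[Si](CC)(CC)OS(=O)(=O)C(F)(F)F
Why: Silyl triflate silylation covers the primary and the tertiary C4 hydroxyl alike (and would re-silylate C11 had step 8 loosened it), so no Grignard reagent is consumed by free hydroxyls later.

**Step 10**
Reactants: 13 1β-[(triethylsilyloxy)methyl]-4α,11-bis(triethylsilyloxy)eudesmane
Product: 15 4α,11-bis(triethylsilyloxy)eudesmane-1β-carbaldehyde, via alkoxysulfonium chloride 14 (not isolated)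
Conditions: (COCl)2, DMSO, CH2Cl2, −78 → −30 °C; then Et3N, −78 → 0 °C
Reagents that add atoms: none
Why: Swern oxidation applied directly to a primary triethylsilyl ether, a known selective oxidative desilylation in which the activated sulfoxide cleaves only the unhindered primary ether and oxidises it while the two tertiary ethers stay; the 1β-formyl group is equatorial and thus the more stable epimer.

**Step 11**
Reactants: 16 phloroglucinol
Product: 17 3,5-bis(methoxymethoxy)phenol
Conditions: MOMCl (2.0 equiv), i-Pr2NEt, DMF, 0 °C → rt; mono- and tris-ethers separated and recycled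
Reagents that add atoms: chloromethyl methyl ether (MOMCl), COCCl
Why: Statistical Williamson-type O-alkylation gives the known bis-ether in one step, and acetal ethers are chosen because they survive Grignard and lithium reagents, stabilise the later aryllithium and fall off under dilute acid that the two tertiary carbinols tolerate.

**Step 12**
Reactants: 15 4α,11-bis(triethylsilyloxy)eudesmane-1β-carbaldehyde; 17 3,5-bis(methoxymethoxy)phenol; 18 isobutylmagnesium bromide
Product: 22 1β-[(1S)-1-(2-hydroxy-4,6-bis(methoxymethoxy)phenyl)-3-methylbutyl]-4α,11-bis(triethylsilyloxy)eudesmane, via bromomagnesium phenoxide 19 (not isolated), via benzylic magnesium alkoxide 20 (not isolated), via ortho-quinone methide 21 (not isolated)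
Conditions: 17 (1.05 equiv), EtMgBr (1.05 equiv), Et2O, 0 °C; solvent changed to toluene; 15, 0 °C → rt; then i-BuMgBr (4 equiv), −40 °C → rt; aq NH4Cl
Reagents that add atoms: 3,5-bis(methoxymethoxy)phenol 17, COCOc1cc(O)cc(OCOC)c1; isobutylmagnesium bromide 18, CC(C)C[Mg]Br
Why: EtMgBr turns 17 into phenoxide 19, whose magnesium binds the carbonyl oxygen of 15 and delivers C1' to the ortho carbon through a six-membered cyclic array (bond C1a–C1'); i-BuMgBr then deprotonates adduct 20, the ring with its phenoxide and two alkoxy donors expels the magnesium-bound benzylic oxygen to give quinone methide 21, and a further equivalent adds to C1' (bond C1'–C2') with rearomatisation. The closest known reactions are the ortho-selective hydroxyalkylation of magnesium phenoxides by aldehydes and the 1,4-addition of Grignard reagents to ortho-quinone methides released from ortho-hydroxybenzyl alkoxides. No ring is closed; two skeletal bonds form. C1' is controlled by A1,3 strain: in 21 the C1–H bond lies in the plane of the exocyclic double bond, quaternary C10 covers one face and C2 lies on the other, so the Grignard reagent should enter from the C2 side and give 1'S whichever double-bond geometry 21 adopts. The step needs ortho rather than para C-alkylation, which magnesium chelation in toluene secures, and capture of 21 by the Grignard reagent rather than by phenoxide or a 1,5-hydrogen shift, which is secured by using barely more than one equivalent of 19, adding i-BuMgBr only once 15 is consumed and keeping it in excess at low temperature while 21 forms. The formyl-bearing C1 already has its more stable equatorial configuration, so the basic medium should not erode it.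

**Step 13**
Reactants: 22 1β-[(1S)-1-(2-hydroxy-4,6-bis(methoxymethoxy)phenyl)-3-methylbutyl]-4α,11-bis(triethylsilyloxy)eudesmane
Product: 23 1β-[(1S)-3-methyl-1-(2,4,6-tris(methoxymethoxy)phenyl)butyl]-4α,11-bis(triethylsilyloxy)eudesmane
Conditions: MOMCl, i-Pr2NEt, n-Bu4NI (cat.), CH2Cl2, 40 °C
Reagents that add atoms: chloromethyl methyl ether (MOMCl), COCCl
Why: Williamson-type O-alkylation of the remaining phenol removes the acidic proton before the organolithium step and makes the three arene oxygens alike.

**Step 14**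
Reactants: 23 1β-[(1S)-3-methyl-1-(2,4,6-tris(methoxymethoxy)phenyl)butyl]-4α,11-bis(triethylsilyloxy)eudesmane
Product: 24 1β-[(1S)-1-(3,5-dibromo-2,4,6-tris(methoxymethoxy)phenyl)-3-methylbutyl]-4α,11-bis(triethylsilyloxy)eudesmane
Conditions: NBS (2.1 equiv), DMF, 0 °C → rt, dark
Reagents that add atoms: N-bromosuccinimide (NBS), O=C1CCC(=O)N1Br
Why: Electrophilic aromatic bromination of the trialkoxyarene should take its only two free positions, C3a and C5a, under acid-free conditions that spare acetals and silyl ethers.

**Step 15**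
Reactants: 24 1β-[(1S)-1-(3,5-dibromo-2,4,6-tris(methoxymethoxy)phenyl)-3-methylbutyl]-4α,11-bis(triethylsilyloxy)eudesmane
Product: 26 1β-[(1S)-1-(3,5-diformyl-2,4,6-tris(methoxymethoxy)phenyl)-3-methylbutyl]-4α,11-bis(triethylsilyloxy)eudesmane, via dilithio arene 25 (not isolated)
Conditions: t-BuLi (4.4 equiv), THF, −78 °C; then DMF, −78 → 0 °C; aq NH4Cl
Reagents that add atoms: N,N-dimethylformamide (DMF), CN(C)C=O
Why: Double bromine–lithium exchange followed by formylation with a formamide (Bouveault aldehyde synthesis) should install both aldehydes at once, each aryllithium being held by two flanking methoxymethoxy groups.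

**Step 16**
Reactants: 26 1β-[(1S)-1-(3,5-diformyl-2,4,6-tris(methoxymethoxy)phenyl)-3-methylbutyl]-4α,11-bis(triethylsilyloxy)eudesmane
Product: 27 target
Conditions: 2 M aq HCl, THF/MeOH, rt → 40 °C
Reagents that add atoms: none
Why: Acid-catalysed hydrolysis cleaves the three aryl acetal ethers (eased by the ortho formyl groups) and the two triethylsilyl ethers in one operation, under conditions dilute enough that the saturated tertiary alcohols should not dehydrate.

**Compound list**
1 | (R)-α-terpineol | CC1=CC[C@@H](CC1)C(C)(C)O | starting material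
2 | (R)-α-terpineol triethylsilyl ether | CC1=CC[C@@H](CC1)C(C)(C)O[Si](CC)(CC)CC | intermediate
3 | secondary ozonide of 2 (1,2,4-trioxolane across the former ring alkene, both trioxolane epimers) | CC12CC[C@H](CC(O1)OO2)C(C)(C)O[Si](CC)(CC)CC | intermediate (not isolated)
4 | (R)-6-oxo-3-[2-(triethylsilyloxy)propan-2-yl]heptanal | O=CC[C@@H](CCC(C)=O)C(C)(C)O[Si](CC)(CC)CC | intermediate
5 | 2-(triphenylphosphoranylidene)propanal | CC(C=O)=P(c1ccccc1)(c1ccccc1)c1ccccc1 | starting material
6 | (2E,5R)-2-methyl-8-oxo-5-[2-(triethylsilyloxy)propan-2-yl]non-2-enal | O=C/C(C)=C/C[C@@H](CCC(C)=O)C(C)(C)O[Si](CC)(CC)CC | intermediate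
7 | (5R,7E)-8-methyl-5-[2-(triethylsilyloxy)propan-2-yl]deca-7,9-dien-2-one | C=C/C(C)=C/C[C@@H](CCC(C)=O)C(C)(C)O[Si](CC)(CC)CC | intermediate
8 | triethyl phosphonoacetate | CCOC(=O)CP(=O)(OCC)OCC | starting material
9 | ethyl (2E,6R,8E)-3,9-dimethyl-6-[2-(triethylsilyloxy)propan-2-yl]undeca-2,8,10-trienoate | CCOC(=O)/C=C(\C)CC[C@H](C/C=C(\C)C=C)C(C)(C)O[Si](CC)(CC)CC | intermediate
10 | ethyl 11-(triethylsilyloxy)eudesm-3-ene-1β-carboxylate (trans-fused, 1β-ester equatorial) | CCOC(=O)[C@@H]1CC=C(C)[C@@H]2C[C@H](C(C)(C)O[Si](CC)(CC)CC)CC[C@]21C | intermediate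
11 | ethyl 3α,4α-epoxy-11-(triethylsilyloxy)eudesmane-1β-carboxylate | CCOC(=O)[C@@H]1C[C@H]2O[C@@]2(C)[C@@H]3C[C@H](C(C)(C)O[Si](CC)(CC)CC)CC[C@]31C | intermediate
12 | 1β-(hydroxymethyl)-11-(triethylsilyloxy)eudesman-4α-ol | OC[C@@H]1CC[C@@](C)(O)[C@@H]2C[C@H](C(C)(C)O[Si](CC)(CC)CC)CC[C@]21C | intermediate
13 | 1β-[(triethylsilyloxy)methyl]-4α,11-bis(triethylsilyloxy)eudesmane | CC[Si](CC)(CC)OC[C@@H]1CC[C@@](C)(O[Si](CC)(CC)CC)[C@@H]2C[C@H](C(C)(C)O[Si](CC)(CC)CC)CC[C@]21C | intermediate
14 | alkoxydimethylsulfonium chloride at the primary oxygen of 13 | C[S+](C)OC[C@@H]1CC[C@@](C)(O[Si](CC)(CC)CC)[C@@H]2C[C@H](C(C)(C)O[Si](CC)(CC)CC)CC[C@]21C.[Cl-] | intermediate (not isolated)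
15 | 4α,11-bis(triethylsilyloxy)eudesmane-1β-carbaldehyde | O=C[C@@H]1CC[C@@](C)(O[Si](CC)(CC)CC)[C@@H]2C[C@H](C(C)(C)O[Si](CC)(CC)CC)CC[C@]21C | intermediate (precursor of the key step)
16 | phloroglucinol | Oc1cc(O)cc(O)c1 | starting material
17 | 3,5-bis(methoxymethoxy)phenol | COCOc1cc(O)cc(OCOC)c1 | intermediate
18 | isobutylmagnesium bromide | CC(C)C[Mg]Br | starting material
19 | bromomagnesium 3,5-bis(methoxymethoxy)phenoxide | COCOc1cc(O[Mg]Br)cc(OCOC)c1 | intermediate (not isolated)
20 | benzylic bromomagnesium alkoxide from ortho addition of 19 to 15 (both C1' epimers) | COCOc1cc(O)c(C(O[Mg]Br)[C@@H]2CC[C@@](C)(O[Si](CC)(CC)CC)[C@@H]3C[C@H](C(C)(C)O[Si](CC)(CC)CC)CC[C@]32C)c(OCOC)c1 | intermediate (not isolated)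
21 | ortho-quinone methide with C1a=C1' exocyclic double bond (geometry not fixed) | COCOC1=CC(=O)C(=C[C@@H]2CC[C@@](C)(O[Si](CC)(CC)CC)[C@@H]3C[C@H](C(C)(C)O[Si](CC)(CC)CC)CC[C@]32C)C(OCOC)=C1 | intermediate (not isolated)
22 | 1β-[(1S)-1-(2-hydroxy-4,6-bis(methoxymethoxy)phenyl)-3-methylbutyl]-4α,11-bis(triethylsilyloxy)eudesmane | CC(C)C[C@H](c1c(O)cc(OCOC)cc1OCOC)[C@@H]1CC[C@@](C)(O[Si](CC)(CC)CC)[C@@H]2C[C@H](C(C)(C)O[Si](CC)(CC)CC)CC[C@]21C | intermediate (product of the key step)
23 | 1β-[(1S)-3-methyl-1-(2,4,6-tris(methoxymethoxy)phenyl)butyl]-4α,11-bis(triethylsilyloxy)eudesmane | CC(C)C[C@H](c1c(OCOC)cc(OCOC)cc1OCOC)[C@@H]1CC[C@@](C)(O[Si](CC)(CC)CC)[C@@H]2C[C@H](C(C)(C)O[Si](CC)(CC)CC)CC[C@]21C | intermediate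
24 | 3a,5a-dibromide of 23 | CC(C)C[C@H](c1c(OCOC)c(Br)c(OCOC)c(Br)c1OCOC)[C@@H]1CC[C@@](C)(O[Si](CC)(CC)CC)[C@@H]2C[C@H](C(C)(C)O[Si](CC)(CC)CC)CC[C@]21C | intermediate
25 | 3a,5a-dilithio arene from 24 | CC(C)C[C@H](c1c(OCOC)c([Li])c(OCOC)c([Li])c1OCOC)[C@@H]1CC[C@@](C)(O[Si](CC)(CC)CC)[C@@H]2C[C@H](C(C)(C)O[Si](CC)(CC)CC)CC[C@]21C | intermediate (not isolated)
26 | 3a,5a-dialdehyde (fully protected target) | CC(C)C[C@H](c1c(OCOC)c(C=O)c(OCOC)c(C=O)c1OCOC)[C@@H]1CC[C@@](C)(O[Si](CC)(CC)CC)[C@@H]2C[C@H](C(C)(C)O[Si](CC)(CC)CC)CC[C@]21C | intermediate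
27 | target (1S,4R,5R,7R,10S,1'S) | CC(C)C[C@H](c1c(O)c(C=O)c(O)c(C=O)c1O)[C@@H]1CC[C@@](C)(O)[C@@H]2C[C@H](C(C)(C)O)CC[C@]21C | target

**Totals**
Total step count: 16. Longest linear sequence: 15 steps (steps 1–10 and 12–16, from (R)-α-terpineol); step 11 is a one-step branch.

**Three steps most likely to fail**

1. Step 12. What may go wrong: the hindered aldehyde is hydroxyalkylated slowly; the quinone methide, formed near ambient temperature, is lost to a 1,5-hydrogen shift, to a second arylation or to hydride transfer from the Grignard reagent; or it is attacked with weak facial selectivity. The fallback generates the quinone methide stepwise and at low temperature from an activated carbonate. Setting out from 15 and 17, the hydroxyalkylation alone (17, EtMgBr, toluene, 0 °C; then 15; buffered aqueous quench) gives the ortho-hydroxybenzyl alcohol F1. Boc2O, i-Pr2NEt and catalytic DMAP in CH2Cl2 at 0 °C acylate its phenol to the aryl tert-butyl carbonate F2. i-BuMgBr (3 equiv) in Et2O at −78 °C then forms the benzylic alkoxide, the carbonate migrates to it and is expelled by the phenoxide, and the quinone methide 21 is trapped as it forms, which returns to 22.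

2. Step 6. What may go wrong: the endo preference at 190 °C is too small, so cis-fused cycloadduct forms alongside, or the trisubstituted enoate reacts so slowly that the diene polymerises. The fallback uses a Lewis-acid-activated enal as dienophile. Setting out from 9, i-Bu2AlH (CH2Cl2, −78 °C) gives the trienol F3 and MnO2 (CH2Cl2, rt) the trienal F4. Me2AlCl (CH2Cl2, −78 → −20 °C) then closes both rings to the octalin aldehyde F5 under tighter endo control. NaClO2, NaH2PO4 and 2-methyl-2-butene in t-BuOH/H2O give the octalin acid F6, and EtI, K2CO3, DMF returns to 10.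

3. Step 8. What may go wrong: hydride attack at C3 runs against the trans-diaxial opening preferred by the rigid ring, so the epoxide may open slowly, or rearrange to a C3 ketone under Lewis-acidic aluminium species and end as a secondary alcohol. The fallback replaces SN2 hydride opening by electron-transfer cleavage. Setting out from 11, i-Bu2AlH (CH2Cl2, −78 °C) reduces only the ester and gives the epoxy alcohol F7. After deprotonation with n-BuLi, lithium 4,4'-di-tert-butylbiphenylide (LiDBB) in THF at −78 °C, then MeOH, cleaves the C3–O bond through the radical anion to the secondary carbanion and the tertiary alkoxide, with no demand on trajectory, which returns to 12.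

**Further compounds**
F1 | step 12 | ortho-hydroxybenzyl alcohol from 15 and 17 (both C1' epimers) | COCOc1cc(O)c(C(O)[C@@H]2CC[C@@](C)(O[Si](CC)(CC)CC)[C@@H]3C[C@H](C(C)(C)O[Si](CC)(CC)CC)CC[C@]32C)c(OCOC)c1
F2 | step 12 | aryl tert-butyl carbonate of F1 | COCOc1cc(OC(=O)OC(C)(C)C)c(C(O)[C@@H]2CC[C@@](C)(O[Si](CC)(CC)CC)[C@@H]3C[C@H](C(C)(C)O[Si](CC)(CC)CC)CC[C@]32C)c(OCOC)c1
F3 | step 6 | (2E,6R,8E)-3,9-dimethyl-6-[2-(triethylsilyloxy)propan-2-yl]undeca-2,8,10-trien-1-ol | OC/C=C(\C)CC[C@H](C/C=C(\C)C=C)C(C)(C)O[Si](CC)(CC)CC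
F4 | step 6 | (2E,6R,8E)-3,9-dimethyl-6-[2-(triethylsilyloxy)propan-2-yl]undeca-2,8,10-trienal | O=C/C=C(\C)CC[C@H](C/C=C(\C)C=C)C(C)(C)O[Si](CC)(CC)CC
F5 | step 6 | 11-(triethylsilyloxy)eudesm-3-ene-1β-carbaldehyde | O=C[C@@H]1CC=C(C)[C@@H]2C[C@H](C(C)(C)O[Si](CC)(CC)CC)CC[C@]21C
F6 | step 6 | 11-(triethylsilyloxy)eudesm-3-ene-1β-carboxylic acid | OC(=O)[C@@H]1CC=C(C)[C@@H]2C[C@H](C(C)(C)O[Si](CC)(CC)CC)CC[C@]21C
F7 | step 8 | 3α,4α-epoxy-1β-(hydroxymethyl)-11-(triethylsilyloxy)eudesmane | OC[C@@H]1C[C@H]2O[C@@]2(C)[C@@H]3C[C@H](C(C)(C)O[Si](CC)(CC)CC)CC[C@]31C
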